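Remark on the chemistry: positions are numbered as in eremophilanes at every stage, also before ring B exists (ring A = C1–C5 and C10, ring B = C5–C10, C14 = methyl on C5, C15 = methyl on C4, C11–C13 = isopropenyl on C7, C6–C8 = the arm on C5, C9 = the carbon on C10); β is the face of C14; compounds 6, 7, 27 (THF solution) and 29 are assumed to be purchasable.

## Structural features

Compound 33 is a trans-fused decalin of the eremophilane type: ring A (C1–C5, C10) and ring B (C5–C10) share the C5–C10 bond, C5 is quaternary and carries the angular methyl C14 (β), and C10 carries an α hydrogen. There are seven stereocentres; six of them, C4–C5–C10–C9–C8–C7, form an unbroken chain around the ring fusion, and C2 stands alone in ring A. C4 and C5 hold cis (β,β) methyl groups, C2 an axial α hydroxyl, C9 an equatorial α oxygen that is acylated, C8 an axial α hydroxyl cis to it, and C7 a β isopropenyl group that is axial and 1,3-syn to C14. The C7 isopropenyl and the C8 hydroxyl are therefore trans-diaxial, which is the pattern left by axial opening of a 7α,8α-epoxide. Fragile elements are the (Z)-3-methylpent-2-enoate (Z/E isomerisation, deconjugation through a dienolate or vinylketene, 1,2-acyl shift to the cis C8 hydroxyl), the isopropenyl group (drift to isopropylidene), and any C8 ketone with the axial C7 group in place, which would epimerise at C7. The real difficulty lies in ring B: three adjacent functionalised centres C7–C8–C9 with the largest group forced axial against C14, and a cis-diol that must be acylated on one oxygen only. A second difficulty is the C4 methyl, which must be set on a conformationally mobile ring A before ring B exists. The key step exploits the vicinal cis oxygens on C8 and C9 of ring B: both carbons carry oxygen, so C8–C9 can be made by reductive coupling of two aldehyde carbons held trans on C5 and C10 of ring A.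

## Logic of the disconnections

**33 ⇒ 32 ⇒ 28 + 29.** The O–Si bond at C2 and the C9 O–acyl bond are cut last. The enoate is the most fragile group, so it enters after all organometallic, oxidative and reductive steps. This leaves a diol with one silyl ether. The forward step must acylate the equatorial O9 and not O8, must not scramble the Z alkene, and the final desilylation must not create an alkoxide next to the ester.

**28 ⇒ 26 + 27.** The C7–C11 bond is cut. The trans-diaxial C7 substituent and C8 hydroxyl are the retron of an axial epoxide opening, which sets C7 and C8 together. No C8 ketone is ever made, so no epimerisable axial C7 centre arises and no hydride has to pass the axial isopropenyl group. The demand is attack at C7 from the β face, 1,3 to C14.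

**26 ⇒ 25.** The two epoxide C–O bonds are cut. The α face of C7=C8 is both the open face (opposite C14) and the face of the allylic 9α-hydroxyl, so both controls point the same way. The demand is only face selectivity.

**25 ⇒ 23 ⇒ 21 ⇒ 19.** No skeletal bond is cut; the C8 oxygen of 19 is traded for the C7=C8 alkene. This spends the C8 oxygen as a leaving group to reach C7, and step 15 returns an oxygen to C8 on the same face. Substitution must occur at C8 (axial C–O, open β side) and not at C9, and the elimination must run away from C9.

**19 ⇒ 17.** The C8–C9 bond is cut (key step). Ring B and the C9 stereocentre go back to two aldehydes on a single ring. The forward coupling must be intramolecular, chelation-controlled and must place the C9 oxygen equatorial.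

**17 ⇒ 16 ⇒ 15.** The oxidation level at C8 and C9 is adjusted and both C–O bonds are exchanged for C–Si bonds. Silicon-masked hydroxyls survive the protecting-group change at C2 and the hydrogenation, and both aldehydes are released together, so no hydroxy aldehyde stage exists. The demand is a double C–Si oxidation that spares the secondary silyl ether.

**15 ⇒ 14 ⇒ 13.** The C4–H bond is cut. On the mobile ring A neither face of the C4 methylene is reliably shielded, so the free axial 2α-hydroxyl of 13 is used to deliver hydrogen to the α face. The price is that the C2 oxygen must be free in 13 and silylated again in 15, and that no other alkene or hydroxyl may be present.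

**13 ⇒ 11.** The C4=C15 bond is cut back to a ketone. The forward methylenation must be non-basic (β-silyloxy ketone) and must tolerate the neighbouring quaternary C5.

**11 ⇒ 10.** The C8–Si bond is cut back to an allyl group. This removes the second alkene before the hydrogenation and brings C8 to the same masked level as C9.

**10 ⇒ 5 + 6 + 7.** The C9–C10 and C5–C6 bonds are cut. Ring A falls back to an enone with one stereocentre. The forward conjugate addition must go anti to the C2 oxygen and the enolate alkylation anti to the new C10 arm, which makes C14 and the C10 arm cis.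

**5 ⇒ 4 ⇒ 3 ⇒ 1.** The C2–O bond is exchanged for the C–C bond to the isopropenyl group of 1. The oxidative degradation proceeds with retention, so the configuration of 1 becomes the 2α oxygen of 33.

## Other disconnections considered

**Alternative 1:** Cut C5–C10 and C6–C7 together, so both rings arise in one intramolecular Diels–Alder reaction.
- Forward step: heating triene A1 (silyloxy diene C7=C8–C9(OSi)=C10, 1,1-disubstituted alkene C5=C6, tether C1–C4 with C2 as a dioxolane, C4 the only stereocentre) would give A2.
- In favour: two rings, two C–C bonds and the centres C5, C7 and C10 in one step. A2 already carries the isopropenyl group on C7 and an enol ether across C8–C9, whose oxidation would bring in the C8 oxygen next to a C9 carbonyl.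
- Against: the dienophile is unactivated and 1,1-disubstituted and the diene is electron-rich, so the pairing is electronically mismatched and needs high temperature. The silyl enol ether and the conjugated triene can then isomerise, and the diene unit C12=C11–C7=C8 can compete. Trans fusion and the C7 configuration must be induced by C4 alone, through a transition state that puts the isopropenyl group syn to the forming angular methyl.
- Comparison: on structure, A2 maps more of 33 than 19 does. On mechanism, the cycloaddition is concerted and stereospecific but its facial and endo/exo preferences are weakly biased, whereas the chosen closure works on an existing ring with a chelate and an axial methyl as control elements. On step economy the alternative is the better plan; on the reliability of each stereocentre the chosen plan is better.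

**Alternative 2:** Cut C9–C10 and C5–C6 on ring A, leaving ring B for a later closure.
- Forward step: copper-mediated vinyl addition to C10 of 5 and alkylation of the enolate at C5 with a (Z)-iodoallyl bromide would give A3.
- In favour: it uses the same enone 5 and the same relay of stereochemistry as step 4, so at this stage it is the equal of the chosen plan. The alkenyl iodide allows a CrCl2/NiCl2-mediated closure onto a C9 aldehyde, which would give a C7=C8 allylic alcohol of the type of 25 directly; this saves steps 12–14 and is the better plan for ring B.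
- Against: A3 still has the C4 ketone. Turning it into the β methyl needs methylenation and hydrogenation in the presence of a vinyl group and an alkenyl iodide, which rules out the hydroxyl-directed hydrogenation of step 7. The vinyl group must later be cleaved to the aldehyde without touching the iodoalkene. The C9 carbinol configuration in a chromium-mediated closure is not fixed by a chelate.
- Comparison: on structure it delivers the C7 unsaturation for free. On mechanism it is a polar addition with less inherent control at C9 than the ketyl coupling. On step economy it is better after ring closure and unsolved before it (C4).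

**Alternative 3:** Cut C5–C14 by way of a cyclopropane C5–C14–C10.
- Forward step: octalinol A4 (tetrasubstituted C5=C10, 9β-hydroxyl) would be cyclopropanated by Et2Zn/CH2I2 on the hydroxyl face to A5. Oxidation at C9 and reductive cleavage of C10–C14 would then leave the C5 methyl and the C10 hydrogen.
- In favour: methylene transfer is concerted and its face is fixed by the hydroxyl, so the quaternary centre is set with a confidence equal to or higher than that of the enolate alkylation in step 4. The C9 ketone needed for ring opening could also serve to set the 9α oxygen.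
- Against: it solves a problem the chosen plan does not have, since C14 arrives with 1. C7 and C8 remain unfunctionalised, A4 must already contain the C2 and C4 centres, and the 9β-hydroxyl must be inverted.
- Comparison: on structure it gives the bicyclic core with ring B bare at C7 and C8. On mechanism it is the equal or the better for C5. On step economy it is worse because of the extra redox changes.

Key step: step 11

## Route

Step 1
Reactants: 1 (R)-(−)-carvone
Product: 3 (R)-5-acetoxy-2-methylcyclohex-2-en-1-one, via methoxy hydroperoxide 2 (not isolated)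
Conditions: O3, CH2Cl2/MeOH, −78 °C; then Ac2O, Et3N, DMAP (cat.), 0 °C → rt
Reagents that add atoms: ozone, [O-][O+]=O (ring-bound oxygen); methanol, CO (carbonyl oxygen of the acetate)
Why: Ozone attacks only the electron-rich isopropenyl alkene and methanol traps the carbonyl oxide as 2; acetylation of the hydroperoxide triggers the Criegee rearrangement, in which the ring carbon migrates from carbon to oxygen with retention, so the new C–O bond has the configuration of the old C–C bond.

Step 2
Reactants: 3 (R)-5-acetoxy-2-methylcyclohex-2-en-1-one
Product: 4 (R)-5-hydroxy-2-methylcyclohex-2-en-1-one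
Conditions: K2CO3 (cat.), MeOH, 0 °C
Reagents that add atoms: none
Why: Transesterification to methanol removes the acetate; low temperature and catalytic base should keep β-elimination of the hydroxy ketone in check.

Step 3
Reactants: 4 (R)-5-hydroxy-2-methylcyclohex-2-en-1-one
Product: 5 (R)-5-(tert-butyldimethylsilyloxy)-2-methylcyclohex-2-en-1-one
Conditions: TBSCl, imidazole, DMF, rt
Reagents that add atoms: tert-butyldimethylsilyl chloride, CC(C)(C)[Si](C)(C)Cl
Why: Standard silylation of a secondary alcohol; the silyl ether is inert to the organometallic steps and acts as the steric marker for step 4.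

Step 4
Reactants: 5 (R)-5-(tert-butyldimethylsilyloxy)-2-methylcyclohex-2-en-1-one; 6 (chloromethyl)dimethylphenylsilane; 7 allyl bromide
Product: 10 ring-A ketone (5α-allyl-5β-methyl-10β-[(dimethylphenylsilyl)methyl]-2α-(tert-butyldimethylsilyloxy)cyclohexan-4-one), via Grignard reagent 8 (not isolated), via magnesium enolate 9 (not isolated)
Conditions: 6, Mg, THF, 45 °C; then 5, CuBr·SMe2 (10 mol %), THF, −40 °C; then 7, DMPU, −40 °C → rt
Reagents that add atoms: (chloromethyl)dimethylphenylsilane 6, ClC[Si](C)(C)c1ccccc1; allyl bromide 7, C=CCBr
Why: Copper-catalysed conjugate addition of a Grignard reagent to a 5-substituted cyclohexenone goes anti to the 5-substituent, so the C10 arm is trans to the silyloxy group; the regiodefined enolate 9 is then allylated anti to that arm (tandem conjugate addition–enolate alkylation), making C5 quaternary with C14 cis to the C10 arm.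

Step 5
Reactants: 10 ring-A ketone with the allyl group
Product: 11 ring-A ketone with a 5α-[3-(dimethylphenylsilyl)propyl] arm
Conditions: PhMe2SiH, Pt2[(CH2=CHSiMe2)2O]3 (0.5 mol %), toluene, rt → 50 °C
Reagents that add atoms: dimethylphenylsilane, C[SiH](C)c1ccccc1
Why: Hydrosilylation catalysed by zerovalent platinum adds silicon to the terminal carbon of the only monosubstituted alkene; the hindered ketone and the silyl ether are inert, and C8 becomes a masked alcohol that no longer interferes with hydrogenation.

Step 6
Reactants: 11 ring-A ketone with two C–SiMe2Ph arms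
Product: 13 4-methylene-2α-ol (5β-methyl-4-methylene-5α-[3-(dimethylphenylsilyl)propyl]-10β-[(dimethylphenylsilyl)methyl]cyclohexan-2α-ol), via methylene silyl ether 12 (not isolated)
Conditions: Cp2TiMe2, toluene, 75 °C; filtration; then TBAF, THF, rt
Reagents that add atoms: dimethyltitanocene Cp2TiMe2, C[Ti](C)(C1C=CC=C1)C1C=CC=C1
Why: The titanium methylidene formed on heating Cp2TiMe2 methylenates hindered, base-sensitive ketones without enolisation, so the β-silyloxy group is not eliminated; fluoride then frees the C2 hydroxyl while the alkyl–SiMe2Ph bonds stay intact.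

Step 7
Reactants: 13 4-methylene-2α-ol
Product: 14 4β-methyl-2α-ol (4β,5β-dimethyl-5α-[3-(dimethylphenylsilyl)propyl]-10β-[(dimethylphenylsilyl)methyl]cyclohexan-2α-ol)
Conditions: [Ir(cod)(PCy3)(py)]PF6 (5 mol %), H2 (1 atm), CH2Cl2, rt
Reagents that add atoms: none
Why: Hydroxyl-directed hydrogenation of a homoallylic alcohol: the axial 2α-hydroxyl binds the cationic iridium and hydrogen is delivered to the α face of C4=C15, so C15 ends β, cis to C14; if the alkene first moves into the ring it becomes an allylic alcohol that is reduced from the same face.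

Step 8
Reactants: 14 4β-methyl-2α-ol
Product: 15 2α-silyl ether of 14
Conditions: TBSOTf, 2,6-lutidine, CH2Cl2, −78 → 0 °C
Reagents that add atoms: tert-butyldimethylsilyl triflate, CC(C)(C)[Si](C)(C)OS(=O)(=O)C(F)(F)F
Why: Silyl triflate with a hindered pyridine base silylates the axial secondary alcohol, the only hydroxyl present, which is why the primary oxygens are still carried as C–Si bonds at this point.

Step 9
Reactants: 15 2α-silyl ether with two C–SiMe2Ph arms
Product: 16 diol (3-[10β-(hydroxymethyl)-4β,5β-dimethyl-2α-(tert-butyldimethylsilyloxy)cyclohex-5α-yl]propan-1-ol)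
Conditions: KBr, AcOOH, NaOAc, AcOH, 0 °C → rt
Reagents that add atoms: peracetic acid, CC(=O)OO
Why: Fleming–Tamao oxidation: bromodesilylation of each phenyl group makes silicon electrophilic and the peracid then inserts oxygen into both primary C–Si bonds in one operation; the acetate buffer should spare the secondary silyl ether.

Step 10
Reactants: 16 diol
Product: 17 dialdehyde (C10 formyl and C5 3-oxopropyl on the 2α-silyloxy-4β,5β-dimethylcyclohexane)
Conditions: (COCl)2, DMSO, CH2Cl2, −78 °C; then Et3N, −78 → 0 °C; used crude
Reagents that add atoms: none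
Why: Swern oxidation converts both primary alcohols at the same time at low temperature, so no hydroxy aldehyde accumulates and the C10 centre next to the new aldehyde is exposed to base only briefly.

Step 11
Reactants: 17 dialdehyde
Product: 19 2α-(tert-butyldimethylsilyloxy)-4β,5β-dimethyl-trans-decalin-8α,9α-diol, via samarium diolate 18 (not isolated)
Conditions: SmI2 (2.5 equiv), t-BuOH (2 equiv), THF, −78 °C → rt, slow addition at high dilution; aq. NaHCO3
Reagents that add atoms: none
Why: Divalent samarium transfers one electron to each aldehyde and the ketyl oxygens stay bound to trivalent samarium; the C8 ketyl carbon joins the C9 carbonyl (or ketyl) carbon in a 6-exo closure that forms C8–C9 and ring B, and work-up of 18 releases 19. The closest known reaction type is the SmI2-mediated intramolecular pinacol coupling of 1,6-dialdehydes to cis-cyclohexane-1,2-diols. The two arms can meet only when both are equatorial on ring A, so ring B grows as a chair fused trans. At C9 the oxygen should go equatorial (α), because the axial position is 1,3-diaxial to C14. At C8 the samarium bridge holds the two oxygens syn while the bond forms, so the C8 oxygen is cis to that on C9 and hence axial and α. The step needs coupling to win over simple reduction and over intermolecular coupling (only a weak proton source, no strongly activating additive, high dilution), cis over trans (chelation) and α,α over β,β (C14). No base is present, so C10 is not epimerised, and the silyl ether is inert to the reductant.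

Step 12
Reactants: 19 cis-8α,9α-diol
Product: 21 8α,9α-cyclic sulfate, via cyclic sulfite 20 (not isolated)
Conditions: SOCl2, Et3N, CH2Cl2, 0 °C; then RuCl3 (cat.), NaIO4, MeCN/H2O, 0 °C
Reagents that add atoms: thionyl chloride, O=S(Cl)Cl; sodium periodate, [Na+].[O-]I(=O)(=O)=O
Why: A cis-diol closes to the five-membered sulfite, which ruthenium tetroxide made in the flask oxidises to the cyclic sulfate; this activates the diol for substitution without a protecting group, and no other oxidisable site is present.

Step 13
Reactants: 21 cyclic sulfate
Product: 23 8β-(phenylselanyl)-9α-ol, via sulfate monoester 22 (not isolated)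
Conditions: (PhSe)2, NaBH4, EtOH/THF, 0 °C → rt; then H2SO4 (cat.), H2O (2 equiv), THF, rt
Reagents that add atoms: diphenyl diselenide, c1ccc(cc1)[Se][Se]c1ccccc1
Why: The selenolate opens the cyclic sulfate by SN2 at C8, where the C–O bond is axial and the β side is open, while backside approach to C9 is blocked by the 1,3-diaxial C14 and the ring fusion; C8 is inverted, and mild acid then cleaves the sulfate monoester at sulfur so C9 keeps its configuration.

Step 14
Reactants: 23 8β-(phenylselanyl)-9α-ol
Product: 25 allylic alcohol (2α-silyloxy-4β,5β-dimethyl-10αH-octal-7-en-9α-ol), via selenoxide 24 (not isolated)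
Conditions: H2O2 (30% aq.), pyridine, CH2Cl2, 0 °C → rt
Reagents that add atoms: none
Why: Oxidation to the selenoxide is followed by syn elimination, which for β-hydroxy selenoxides runs away from the carbinol carbon and here uses the 7β hydrogen, giving the C7=C8 alkene with the 9α-hydroxyl untouched.

Step 15
Reactants: 25 allylic alcohol
Product: 26 7α,8α-epoxy-9α-ol
Conditions: mCPBA, NaHCO3, CH2Cl2, 0 °C
Reagents that add atoms: 3-chloroperbenzoic acid, OOC(=O)c1cccc(Cl)c1
Why: Peracid epoxidation of a cyclic allylic alcohol occurs syn to the hydroxyl through hydrogen bonding, and the same α face is the one opposite the axial C14, so both effects should give the α epoxide.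

Step 16
Reactants: 26 7α,8α-epoxy-9α-ol; 27 isopropenylmagnesium bromide
Product: 28 7β-isopropenyl-2α-(tert-butyldimethylsilyloxy)-4β,5β-dimethyl-trans-decalin-8α,9α-diol
Conditions: 27 (4 equiv), CuI (20 mol %), THF, −30 → 0 °C; aq. NH4Cl
Reagents that add atoms: isopropenylmagnesium bromide 27, C=C(C)[Mg]Br
Why: Copper-catalysed Grignard opening of an epoxide follows the Fürst–Plattner rule: attack at C7 from the β face gives the trans-diaxial product directly in a chair, setting 7β-isopropenyl and 8α-hydroxyl with inversion at C7 only; attack at C8 would need a twist-boat and is next to the alkoxide-bearing C9, and the first equivalent of 27 is consumed by the hydroxyl.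

Step 17
Reactants: 28 7β-isopropenyl-8α,9α-diol; 29 (Z)-3-methylpent-2-enoic acid
Product: 32 9α-[(Z)-3-methylpent-2-enoyloxy]-7β-isopropenyl-2α-(tert-butyldimethylsilyloxy)-4β,5β-dimethyl-trans-decalin-8α-ol, via acid chloride 30 (not isolated), via stannylene acetal 31 (not isolated)
Conditions: 29, Me2C=C(Cl)NMe2, CH2Cl2, 0 °C; separately 28, Bu2SnO, toluene, reflux (−H2O); then 30 added to 31, toluene, 0 °C → rt
Reagents that add atoms: (Z)-3-methylpent-2-enoic acid 29, CC/C(C)=C\C(=O)O
Why: Dibutylstannylene acetals of cis-1,2-diols are acylated on the equatorial oxygen, here O9, so O8 needs no protection; the acid chloride is made under neutral conditions without HCl and no amine base is present, which should keep the Z alkene and prevent deconjugation through a vinylketene.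

Step 18
Reactants: 32 silyl-protected ester
Product: 33 target, 2α,8α-dihydroxy-9α-[(Z)-3-methylpent-2-enoyloxy]-10αH-eremophil-11-ene
Conditions: HF·pyridine, pyridine/THF, 0 °C → rt
Reagents that add atoms: none
Why: Buffered hydrogen fluoride cleaves the secondary silyl ether without forming an alkoxide, so the 9→8 acyl shift and isomerisation of the enoate should not be triggered.

## Compound list

1 | (R)-(−)-carvone | CC1=CC[C@H](CC1=O)C(C)=C | starting material
2 | (R)-5-(1-hydroperoxy-1-methoxyethyl)-2-methylcyclohex-2-en-1-one (both configurations at the peroxy carbon) | CC1=CC[C@H](CC1=O)C(C)(OC)OO | intermediate (not isolated)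
3 | (R)-5-acetoxy-2-methylcyclohex-2-en-1-one | CC1=CC[C@H](CC1=O)OC(C)=O | intermediate
4 | (R)-5-hydroxy-2-methylcyclohex-2-en-1-one | CC1=CC[C@H](CC1=O)O | intermediate
5 | (R)-5-(tert-butyldimethylsilyloxy)-2-methylcyclohex-2-en-1-one | CC1=CC[C@H](CC1=O)O[Si](C)(C)C(C)(C)C | intermediate
6 | (chloromethyl)dimethylphenylsilane | ClC[Si](C)(C)c1ccccc1 | starting material
7 | allyl bromide | C=CCBr | starting material
8 | [(dimethylphenylsilyl)methyl]magnesium chloride | Cl[Mg]C[Si](C)(C)c1ccccc1 | intermediate (not isolated)
9 | chloromagnesium enolate (O on C4, C4=C5) with 10β-CH2SiMe2Ph trans to 2α-OTBS | CC1=C(O[Mg]Cl)C[C@H](O[Si](C)(C)C(C)(C)C)C[C@H]1C[Si](C)(C)c1ccccc1 | intermediate (not isolated)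
10 | 5α-allyl-5β-methyl-10β-[(dimethylphenylsilyl)methyl]-2α-(tert-butyldimethylsilyloxy)cyclohexan-4-one (allyl trans to the C10 arm, C10 arm trans to the silyloxy group) | C=CC[C@]1(C)C(=O)C[C@H](O[Si](C)(C)C(C)(C)C)C[C@H]1C[Si](C)(C)c1ccccc1 | intermediate
11 | 5β-methyl-5α-[3-(dimethylphenylsilyl)propyl]-10β-[(dimethylphenylsilyl)methyl]-2α-(tert-butyldimethylsilyloxy)cyclohexan-4-one | C[Si](C)(CCC[C@]1(C)C(=O)C[C@H](O[Si](C)(C)C(C)(C)C)C[C@H]1C[Si](C)(C)c1ccccc1)c1ccccc1 | intermediate
12 | 4-methylene analogue of 11 (2α-OTBS) | C[Si](C)(CCC[C@]1(C)C(=C)C[C@H](O[Si](C)(C)C(C)(C)C)C[C@H]1C[Si](C)(C)c1ccccc1)c1ccccc1 | intermediate (not isolated)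
13 | 5β-methyl-4-methylene-5α-[3-(dimethylphenylsilyl)propyl]-10β-[(dimethylphenylsilyl)methyl]cyclohexan-2α-ol | C[Si](C)(CCC[C@]1(C)C(=C)C[C@H](O)C[C@H]1C[Si](C)(C)c1ccccc1)c1ccccc1 | intermediate
14 | 4β,5β-dimethyl-5α-[3-(dimethylphenylsilyl)propyl]-10β-[(dimethylphenylsilyl)methyl]cyclohexan-2α-ol | C[Si](C)(CCC[C@]1(C)[C@@H](C)C[C@H](O)C[C@H]1C[Si](C)(C)c1ccccc1)c1ccccc1 | intermediate
15 | 2α-O-TBS ether of 14 | C[Si](C)(CCC[C@]1(C)[C@@H](C)C[C@H](O[Si](C)(C)C(C)(C)C)C[C@H]1C[Si](C)(C)c1ccccc1)c1ccccc1 | intermediate
16 | 3-[10β-(hydroxymethyl)-4β,5β-dimethyl-2α-(tert-butyldimethylsilyloxy)cyclohex-5α-yl]propan-1-ol | OCCC[C@]1(C)[C@@H](C)C[C@H](O[Si](C)(C)C(C)(C)C)C[C@H]1CO | intermediate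
17 | ring-A dialdehyde: 10β-formyl, 5α-(3-oxopropyl), 4β,5β-dimethyl, 2α-OTBS | O=CCC[C@]1(C)[C@@H](C)C[C@H](O[Si](C)(C)C(C)(C)C)C[C@H]1C=O | intermediate
18 | bis(diiodosamarium) 8α,9α-diolate of 19 | C1C[C@]2(C)[C@@H](C)C[C@H](O[Si](C)(C)C(C)(C)C)C[C@H]2[C@H](O[Sm](I)I)[C@@H]1O[Sm](I)I | intermediate (not isolated)
19 | 2α-(tert-butyldimethylsilyloxy)-4β,5β-dimethyl-trans-decalin-8α,9α-diol (10α-H) | C1C[C@]2(C)[C@@H](C)C[C@H](O[Si](C)(C)C(C)(C)C)C[C@H]2[C@H](O)[C@@H]1O | intermediate
20 | 8α,9α-cyclic sulfite of 19 (either configuration at sulfur) | C1C[C@]2(C)[C@@H](C)C[C@H](O[Si](C)(C)C(C)(C)C)C[C@H]2[C@@H]3OS(=O)O[C@@H]31 | intermediate (not isolated)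
21 | 8α,9α-cyclic sulfate of 19 | C1C[C@]2(C)[C@@H](C)C[C@H](O[Si](C)(C)C(C)(C)C)C[C@H]2[C@@H]3OS(=O)(=O)O[C@@H]31 | intermediate
22 | sodium 8β-(phenylselanyl)-9α-yl sulfate | C1C[C@]2(C)[C@@H](C)C[C@H](O[Si](C)(C)C(C)(C)C)C[C@H]2[C@H](OS(=O)(=O)[O-])[C@H]1[Se]c1ccccc1.[Na+] | intermediate (not isolated)
23 | 8β-(phenylselanyl)-2α-(tert-butyldimethylsilyloxy)-4β,5β-dimethyl-trans-decalin-9α-ol | C1C[C@]2(C)[C@@H](C)C[C@H](O[Si](C)(C)C(C)(C)C)C[C@H]2[C@H](O)[C@H]1[Se]c1ccccc1 | intermediate
24 | selenoxide of 23 | C1C[C@]2(C)[C@@H](C)C[C@H](O[Si](C)(C)C(C)(C)C)C[C@H]2[C@H](O)[C@H]1[Se](=O)c1ccccc1 | intermediate (not isolated)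
25 | 2α-(tert-butyldimethylsilyloxy)-4β,5β-dimethyl-10αH-octal-7-en-9α-ol | C1=CC[C@]2(C)[C@@H](C)C[C@H](O[Si](C)(C)C(C)(C)C)C[C@H]2[C@@H]1O | intermediate
26 | 7α,8α-epoxy-2α-(tert-butyldimethylsilyloxy)-4β,5β-dimethyl-trans-decalin-9α-ol | O1[C@@H]2C[C@]3(C)[C@@H](C)C[C@H](O[Si](C)(C)C(C)(C)C)C[C@H]3[C@H](O)[C@H]12 | intermediate
27 | isopropenylmagnesium bromide | C=C(C)[Mg]Br | starting material
28 | 7β-isopropenyl-2α-(tert-butyldimethylsilyloxy)-4β,5β-dimethyl-trans-decalin-8α,9α-diol | C=C(C)[C@H]1C[C@]2(C)[C@@H](C)C[C@H](O[Si](C)(C)C(C)(C)C)C[C@H]2[C@H](O)[C@@H]1O | intermediate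
29 | (Z)-3-methylpent-2-enoic acid | CC/C(C)=C\C(=O)O | starting material
30 | (Z)-3-methylpent-2-enoyl chloride | CC/C(C)=C\C(=O)Cl | intermediate (not isolated)
31 | 8α,9α-O-dibutylstannylene acetal of 28 | C=C(C)[C@H]1C[C@]2(C)[C@@H](C)C[C@H](O[Si](C)(C)C(C)(C)C)C[C@H]2[C@@H]3O[Sn](CCCC)(CCCC)O[C@@H]31 | intermediate (not isolated)
32 | 2-O-TBS ether of the target | C=C(C)[C@H]1C[C@]2(C)[C@@H](C)C[C@H](O[Si](C)(C)C(C)(C)C)C[C@H]2[C@H](OC(=O)/C=C(/C)CC)[C@@H]1O | intermediate
33 | 2α,8α-dihydroxy-9α-[(Z)-3-methylpent-2-enoyloxy]-10αH-eremophil-11-ene (CNP0129603.1) | C=C(C)[C@H]1C[C@]2(C)[C@@H](C)C[C@H](O)C[C@H]2[C@H](OC(=O)/C=C(/C)CC)[C@@H]1O | target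

## Step count and least certain steps

Total: 18 steps. Longest linear sequence: 18 steps, from 1 to 33; compounds 6, 7, 27 and 29 enter as purchased materials.

**Step 11 (key step).** The likeliest failures are reduction of the aldehydes to alcohols before they couple, and loss of chelation control at C8. The arm on C5 is flexible, and the carbonyls meet only in the ring-A conformer with axial C14 and an axial silyloxy group. Partial loss of cis control at C8 would be tolerable, because C8 is made planar again in step 14. Fallback: from 17, olefin-forming McMurry coupling with low-valent titanium (TiCl3(DME)1.5, Zn–Cu, DME, reflux, slow addition) would give the C8=C9 alkene F1. Dihydroxylation with OsO4 (cat.)/NMO on the α face, opposite the axial C14, would then return to 19.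

**Step 16.** The likeliest failure is slow opening, because a branched sp2 nucleophile must approach C7 axially, 1,3 to C14; rearrangement of the epoxy alcohol or attack at C8 could then compete. Fallback: from 26, the slimmer lithium (trimethylsilyl)acetylide with BF3·OEt2 (THF, −78 °C) would open the epoxide in the same diaxial sense to the silylalkyne F2. K2CO3/MeOH would give the 7β-ethynyl diol F3. Negishi carboalumination (Me3Al, Cp2ZrCl2 (cat.), CH2Cl2; then H2O) would place methyl on the internal alkyne carbon and return to 28.

**Step 13.** The likeliest failure is competing substitution at C9 or base-induced elimination of the sulfate, since the regiochemistry rests on the axial C8–O bond being the more accessible one. Fallback: from 19, Bu2SnO (toluene, reflux) would give the stannylene acetal F4, and benzoyl chloride would acylate the equatorial O9 to the 9α-benzoate F5. Methyl N-(triethylammoniosulfonyl)carbamate (benzene, 50 °C) would dehydrate the axial 8α-hydroxyl by syn elimination to the allylic benzoate F6; only the cis 7α hydrogen is available, because C9 has no α hydrogen. K2CO3/MeOH would return to 25.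

**Step 4.** The likeliest failure is sluggish C-allylation of the chloromagnesium enolate at the tetrasubstituted carbon, which would leave the protonated conjugate adduct. Fallback: from 5 and 8, the same copper-catalysed addition in the presence of Me3SiCl would give the silyl enol ether F7, which is isolated. MeLi (THF, 0 °C) would release the lithium enolate F8, and allylation with 7 in THF/DMPU would return to 10.

**Step 17.** The likeliest failures are acyl transfer to O8 (directly or by 1,2-shift) and Z/E drift of the activated acid. Fallback: from 28, 2-chloro-1,1,1-trimethoxyethane with camphorsulfonic acid (cat.) would give the cyclic orthoester F9. Aqueous acetic acid opens such orthoesters of cis-diols to the axial ester, here the 8α-chloroacetate F10. Yamaguchi esterification of the now unique 9α-hydroxyl with 29 (2,4,6-trichlorobenzoyl chloride, Et3N, DMAP, toluene) would give the mixed diester F11. Thiourea/NaHCO3 in EtOH would remove the chloroacetate and return to 32.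

## Further compounds

F1 | step 11 | 2α-(tert-butyldimethylsilyloxy)-4β,5β-dimethyl-10αH-octal-8-ene | C1C[C@]2(C)[C@@H](C)C[C@H](O[Si](C)(C)C(C)(C)C)C[C@H]2C=C1
F2 | step 16 | 7β-[(trimethylsilyl)ethynyl]-2α-(tert-butyldimethylsilyloxy)-4β,5β-dimethyl-trans-decalin-8α,9α-diol | C[Si](C)(C)C#C[C@H]1C[C@]2(C)[C@@H](C)C[C@H](O[Si](C)(C)C(C)(C)C)C[C@H]2[C@H](O)[C@@H]1O
F3 | step 16 | 7β-ethynyl-2α-(tert-butyldimethylsilyloxy)-4β,5β-dimethyl-trans-decalin-8α,9α-diol | C#C[C@H]1C[C@]2(C)[C@@H](C)C[C@H](O[Si](C)(C)C(C)(C)C)C[C@H]2[C@H](O)[C@@H]1O
F4 | step 13 | 8α,9α-O-dibutylstannylene acetal of 19 | C1C[C@]2(C)[C@@H](C)C[C@H](O[Si](C)(C)C(C)(C)C)C[C@H]2[C@@H]3O[Sn](CCCC)(CCCC)O[C@@H]31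
F5 | step 13 | 9α-benzoyloxy-2α-(tert-butyldimethylsilyloxy)-4β,5β-dimethyl-trans-decalin-8α-ol | C1C[C@]2(C)[C@@H](C)C[C@H](O[Si](C)(C)C(C)(C)C)C[C@H]2[C@H](OC(=O)c2ccccc2)[C@@H]1O
F6 | step 13 | 9α-benzoyloxy-2α-(tert-butyldimethylsilyloxy)-4β,5β-dimethyl-10αH-octal-7-ene | C1=CC[C@]2(C)[C@@H](C)C[C@H](O[Si](C)(C)C(C)(C)C)C[C@H]2[C@@H]1OC(=O)c1ccccc1
F7 | step 4 | trimethylsilyl enol ether (C4=C5) of the conjugate adduct | CC1=C(O[Si](C)(C)C)C[C@H](O[Si](C)(C)C(C)(C)C)C[C@H]1C[Si](C)(C)c1ccccc1
F8 | step 4 | lithium enolate (C4=C5) of the conjugate adduct | CC1=C(O[Li])C[C@H](O[Si](C)(C)C(C)(C)C)C[C@H]1C[Si](C)(C)c1ccccc1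
F9 | step 17 | 8α,9α-cyclic (chloromethyl)(methoxy) orthoester of 28 | C=C(C)[C@H]1C[C@]2(C)[C@@H](C)C[C@H](O[Si](C)(C)C(C)(C)C)C[C@H]2[C@@H]3OC(CCl)(OC)O[C@@H]31
F10 | step 17 | 8α-chloroacetoxy-7β-isopropenyl-2α-(tert-butyldimethylsilyloxy)-4β,5β-dimethyl-trans-decalin-9α-ol | C=C(C)[C@H]1C[C@]2(C)[C@@H](C)C[C@H](O[Si](C)(C)C(C)(C)C)C[C@H]2[C@H](O)[C@@H]1OC(=O)CCl
F11 | step 17 | 8α-chloroacetate of 32 | C=C(C)[C@H]1C[C@]2(C)[C@@H](C)C[C@H](O[Si](C)(C)C(C)(C)C)C[C@H]2[C@H](OC(=O)/C=C(/C)CC)[C@@H]1OC(=O)CCl
A1 | alternative 1 | acyclic silyloxy triene with C2 dioxolane and the C4 stereocentre | C=C(C)/C=C/C(O[Si](C)(C)C(C)(C)C)=CCC1(OCCO1)C[C@H](C)C(C)=C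
A2 | alternative 1 | trans-fused C9 silyl enol ether with 7β-isopropenyl and C2 dioxolane | C=C(C)[C@H]1C[C@]2(C)[C@@H](C)CC3(OCCO3)C[C@H]2C(O[Si](C)(C)C(C)(C)C)=C1
A3 | alternative 2 | ring-A ketone with C10 vinyl, quaternary C5 and (Z)-iodoallyl arm | I/C=C\C[C@]1(C)C(=O)C[C@H](O[Si](C)(C)C(C)(C)C)C[C@H]1C=C
A4 | alternative 3 | 2α-silyloxy-4β-methyl-Δ5(10)-octalin-9β-ol | O[C@H]1CCCC2=C1C[C@@H](O[Si](C)(C)C(C)(C)C)C[C@@H]2C
A5 | alternative 3 | 5β,10β-methano-bridged decalin-9β-ol | O[C@H]1CCC[C@@]23C[C@@]12C[C@@H](O[Si](C)(C)C(C)(C)C)C[C@@H]3C
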